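**Plan** (ring numbering: C1 = C(Br)(CH2Cl), C2 = neighbouring CHCl, C3 = CH2, C4 = CHCl, C5 = C(CH3)(chloroethenyl), C6 = CH2)
- Retrosynthesis: (a) Br–C1/H–C6 by HBr addition to a C1=C6 alkene; (b) C2–Cl and CH2–Cl from an allylic diol; (c) the C1–C2 ring bond; then C2–C3 (Wittig), C4–Cl, the chloroethenyl C=C (Takai) and the C5–C6 bond (allylic alkynylation).
- Forward: the chain is built around quaternary C5, the alkyne is turned into a (Z)-2-iodoallylic alcohol, and the only ring is closed in step 12 by Ni/Cr-mediated addition of the C1 alkenyl metal to the C2 aldehyde; the two chlorides and the bromide follow.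
- Enabling feature: C1 carries the exocyclic CH2Cl and sits between ring CH2 (C6) and ring CHCl (C2). So C1 can be the iodine-bearing carbon of a C6=C1 iodoalkene with a CH2OH handle, and C2 an aldehyde carbon; the gem-disubstituted C5 favours six-ring closure and shields C6.
- Stereochemistry: C5 from the chiral NHC–copper catalyst; C4 from the chiral amine catalyst; C2 from allylic strain in the ring closure, then SN2 inversion; C1 from anti (trans-diaxial) HBr addition; chloroethenyl E geometry from the Takai reaction.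

Key step: step 12

Assumption: in the two catalyst-controlled steps (3 and 8) the catalyst enantiomer is the one that leads to the configuration drawn, and 3-(methoxymethoxy)prop-1-yne is taken as a purchasable alkyne.

**Step 1**
Reactants: 1 tert-butyl(but-3-yn-1-yloxy)dimethylsilane
Product: 2 (2E)-5-[(tert-butyldimethylsilyl)oxy]-3-methylpent-2-en-1-ol
Conditions: Me3Al, Cp2ZrCl2 (25 mol %), CH2Cl2, 0 °C to rt; then n-BuLi, (CH2O)n, THF, 0 °C to rt
Reagents that add atoms: trimethylaluminium C[Al](C)C; paraformaldehyde (as formaldehyde) C=O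
Why: Negishi zirconium-catalysed syn-carboalumination puts methyl on the internal and aluminium on the terminal alkyne carbon, and the alkenyl alanate traps formaldehyde with retention, which should give only the E allylic alcohol.

**Step 2**
Reactants: 2 (2E)-5-[(tert-butyldimethylsilyl)oxy]-3-methylpent-2-en-1-ol
Product: 3 (2E)-5-[(tert-butyldimethylsilyl)oxy]-3-methylpent-2-en-1-yl diethyl phosphate
Conditions: ClP(O)(OEt)2, Et3N, DMAP (10 mol %), CH2Cl2, 0 °C
Reagents that add atoms: diethyl chlorophosphate CCOP(=O)(Cl)OCC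
Why: O-phosphorylation of the primary allylic alcohol installs the leaving group for copper-catalysed SN2′ substitution and leaves the E alkene untouched.

**Step 3**
Reactants: 3 (2E)-5-[(tert-butyldimethylsilyl)oxy]-3-methylpent-2-en-1-yl diethyl phosphate; 4 3-(methoxymethoxy)prop-1-yne
Product: 5 tert-butyl{[(3R)-3-ethenyl-6-(methoxymethoxy)-3-methylhex-4-yn-1-yl]oxy}dimethylsilane
Conditions: 4, i-Bu2AlH, Et3N (5 mol %), hexanes, 22 °C; then 3, CuCl2·2H2O (5 mol %), chiral sulfonate-bearing imidazolinium salt (carbene precursor, 5.5 mol %), THF, −15 °C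
Reagents that add atoms: none
Why: NHC–copper-catalysed enantioselective allylic substitution with an alkynylaluminium reagent delivers the alkynyl group SN2′ to the methyl-bearing alkene carbon, creating the quaternary centre (later C5) with a vinyl group; its configuration is fixed by the chiral carbene ligand and the E geometry of 3.

**Step 4**
Reactants: 5 tert-butyl{[(3R)-3-ethenyl-6-(methoxymethoxy)-3-methylhex-4-yn-1-yl]oxy}dimethylsilane
Product: 6 (2S)-2-{2-[(tert-butyldimethylsilyl)oxy]ethyl}-5-(methoxymethoxy)-2-methylpent-3-ynal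
Conditions: O3, CH2Cl2–MeOH, −78 °C (dye end point); then PPh3
Reagents that add atoms: ozone [O-][O+]=O
Why: Ozonolysis with reductive work-up cleaves the terminal alkene much faster than the internal alkyne and should give the non-enolisable α-quaternary aldehyde without touching the stereocentre.

**Step 5**
Reactants: 6 (2S)-2-{2-[(tert-butyldimethylsilyl)oxy]ethyl}-5-(methoxymethoxy)-2-methylpent-3-ynal
Product: 7 tert-butyl{[(3R)-3-[(E)-2-chloroethenyl]-6-(methoxymethoxy)-3-methylhex-4-yn-1-yl]oxy}dimethylsilane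
Conditions: CrCl2 (6 equiv), CHCl3 (2 equiv), THF, 65 °C
Reagents that add atoms: chloroform ClC(Cl)Cl
Why: Takai–Utimoto olefination with the chromium carbenoid from chloroform converts the aldehyde into the (E)-2-chloroethenyl group with the usual high E selectivity; alkyne, acetal and silyl ether are inert to divalent chromium.

**Step 6**
Reactants: 7 tert-butyl{[(3R)-3-[(E)-2-chloroethenyl]-6-(methoxymethoxy)-3-methylhex-4-yn-1-yl]oxy}dimethylsilane
Product: 8 (3R)-3-[(E)-2-chloroethenyl]-6-(methoxymethoxy)-3-methylhex-4-yn-1-ol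
Conditions: TBAF, THF, 0 °C
Reagents that add atoms: none
Why: Fluoride-mediated desilylation frees the primary alcohol while the methoxymethyl ether on the propargylic oxygen stays.

**Step 7**
Reactants: 8 (3R)-3-[(E)-2-chloroethenyl]-6-(methoxymethoxy)-3-methylhex-4-yn-1-ol
Product: 9 (3R)-3-[(E)-2-chloroethenyl]-6-(methoxymethoxy)-3-methylhex-4-ynal
Conditions: Dess–Martin periodinane, NaHCO3, CH2Cl2, 0 °C to rt
Reagents that add atoms: none
Why: Dess–Martin oxidation gives the aldehyde under neutral conditions; the neighbouring stereocentre is quaternary and cannot epimerise.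

**Step 8**
Reactants: 9 (3R)-3-[(E)-2-chloroethenyl]-6-(methoxymethoxy)-3-methylhex-4-ynal; 10 (methoxymethyl)triphenylphosphonium chloride
Product: 12 (3S,4R)-3-chloro-4-[(E)-2-chloroethenyl]-1-methoxy-7-(methoxymethoxy)-4-methylhept-1-en-5-yne (E/Z enol ether mixture), via α-chloro aldehyde 11 (not isolated)
Conditions: NCS, trans-2,5-diphenylpyrrolidine (10 mol %, enantiomer that gives the 2R chloride), CH2Cl2, 0 °C; silica plug; then ylide from 10 and KN(SiMe3)2, THF, −78 to 0 °C
Reagents that add atoms: N-chlorosuccinimide O=C1CCC(=O)N1Cl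
Why: Enamine-catalysed α-chlorination sets the secondary chloride (later C4) under catalyst control next to the quaternary centre, and the labile α-chloro aldehyde is trapped at once by Wittig methoxymethylenation, which adds the carbon that becomes C2.

**Step 9**
Reactants: 12 (3S,4R)-3-chloro-4-[(E)-2-chloroethenyl]-1-methoxy-7-(methoxymethoxy)-4-methylhept-1-en-5-yne
Product: 13 (4R,5S)-5-chloro-4-[(E)-2-chloroethenyl]-7,7-dimethoxy-4-methylhept-2-yn-1-ol
Conditions: HCl (from AcCl, 0.3 equiv), MeOH, 40 °C
Reagents that add atoms: methanol CO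
Why: Acid-catalysed addition of methanol turns the enol ether into the dimethyl acetal (a masked aldehyde that tolerates iodine), and the same acid removes the methoxymethyl ether by transacetalisation, freeing the propargylic alcohol that directs the next step.

**Step 10**
Reactants: 13 (4R,5S)-5-chloro-4-[(E)-2-chloroethenyl]-7,7-dimethoxy-4-methylhept-2-yn-1-ol
Product: 15 (2Z,4R,5S)-5-chloro-4-[(E)-2-chloroethenyl]-2-iodo-7,7-dimethoxy-4-methylhept-2-en-1-ol, via alkenylstannane 14 (not isolated)
Conditions: [Cp*RuCl]4 (2 mol %), Bu3SnH, CH2Cl2, rt; then I2, CH2Cl2, 0 °C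
Reagents that add atoms: tributyltin hydride CCCC[SnH](CCCC)CCCC; iodine II
Why: Hydroxyl-directed ruthenium-catalysed trans-hydrostannation puts tin on the alkyne carbon next to CH2OH and hydrogen anti to it, and iododestannylation with retention should give the (Z)-2-iodoallylic alcohol with iodine cis to the quaternary carbon, as the ring closure needs.

**Step 11**
Reactants: 15 (2Z,4R,5S)-5-chloro-4-[(E)-2-chloroethenyl]-2-iodo-7,7-dimethoxy-4-methylhept-2-en-1-ol
Product: 16 (3S,4R,5Z)-3-chloro-4-[(E)-2-chloroethenyl]-7-hydroxy-6-iodo-4-methylhept-5-enal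
Conditions: TFA–H2O (9:1), CH2Cl2, 0 °C
Reagents that add atoms: water O
Why: Acid hydrolysis of the dimethyl acetal releases the aldehyde; the β-chloride is stable to acid and no base is present to eliminate it.

**Step 12**
Reactants: 16 (3S,4R,5Z)-3-chloro-4-[(E)-2-chloroethenyl]-7-hydroxy-6-iodo-4-methylhept-5-enal
Product: 17 (1S,4S,5S)-5-chloro-4-[(E)-2-chloroethenyl]-2-(hydroxymethyl)-4-methylcyclohex-2-en-1-ol
Conditions: CrCl2 (6 equiv), NiCl2 (2 mol %), DMSO–THF (3:1), rt, 0.005 M
Reagents that add atoms: none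
Why: Zerovalent nickel, formed from NiCl2 and CrCl2, inserts into the alkenyl carbon–iodine bond and passes the alkenyl group to trivalent chromium, and the alkenylchromium adds to the tethered aldehyde (intramolecular Nozaki–Hiyama–Kishi reaction). The closest known use is the Ni/Cr ring closure of iodoalkenyl aldehydes to cycloalkenols. The six-membered ring closes by 6-exo-trig attack of C1 on the C2 carbonyl, with the C1=C6 alkene ending up inside the ring, which the Z iodoalkene and the gem-disubstituted C5 both allow. The new carbinol centre C2 is set by the substrate: in the half-chair transition state the C4 chloride is equatorial and the developing C2–O–Cr bond pseudoaxial, away from the C1 hydroxymethyl group (allylic strain), so oxygen should end trans to the C4 chloride. The step needs chemoselectivity for the carbon–iodine bond over the alkenyl and alkyl chlorides, which the far faster oxidative addition to the iodide secures, and no β-elimination of the alkenylchromium, which is unlikely because the β-oxygen is a chromium alkoxide.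

**Step 13**
Reactants: 17 (1S,4S,5S)-5-chloro-4-[(E)-2-chloroethenyl]-2-(hydroxymethyl)-4-methylcyclohex-2-en-1-ol
Product: 18 (3S,4S,6R)-4,6-dichloro-1-(chloromethyl)-3-[(E)-2-chloroethenyl]-3-methylcyclohex-1-ene
Conditions: PPh3 (2.6 equiv), hexachloroacetone, CH2Cl2, −20 to 0 °C
Reagents that add atoms: hexachloroacetone O=C(C(Cl)(Cl)Cl)C(Cl)(Cl)Cl
Why: Appel-type chlorination with triphenylphosphine–hexachloroacetone replaces both allylic hydroxyls by SN2: the primary one gives the chloromethyl group and the ring carbinol is inverted to the C2 chloride, now cis to the C4 chloride; SN2′ attack at C6 is hindered by the neighbouring quaternary carbon.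

**Step 14**
Reactants: 18 (3S,4S,6R)-4,6-dichloro-1-(chloromethyl)-3-[(E)-2-chloroethenyl]-3-methylcyclohex-1-ene
Product: 19 (1R,2R,4S,5S)-1-bromo-2,4-dichloro-5-[(E)-2-chloroethenyl]-1-(chloromethyl)-5-methylcyclohexane
Conditions: HBr (gas, excess), CH2Cl2, −40 to 0 °C, dark, BHT (1 mol %)
Reagents that add atoms: hydrogen bromide Br
Why: Markovnikov ionic hydrobromination of the trisubstituted alkene: the proton goes to C6 (the other cation would be secondary and neopentyl) and bromide enters C1 anti and axial, through the diaxial mode that leads to the chair with both ring chlorides equatorial, which should place bromine cis to the C2 chloride.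

**Compound list**
1 | tert-butyl(but-3-yn-1-yloxy)dimethylsilane | C#CCCO[Si](C)(C)C(C)(C)C | starting material
2 | (2E)-5-[(tert-butyldimethylsilyl)oxy]-3-methylpent-2-en-1-ol | OC/C=C(\C)CCO[Si](C)(C)C(C)(C)C | intermediate
3 | (2E)-5-[(tert-butyldimethylsilyl)oxy]-3-methylpent-2-en-1-yl diethyl phosphate | CCOP(=O)(OCC)OC/C=C(\C)CCO[Si](C)(C)C(C)(C)C | intermediate
4 | 3-(methoxymethoxy)prop-1-yne | C#CCOCOC | starting material
5 | tert-butyl{[(3R)-3-ethenyl-6-(methoxymethoxy)-3-methylhex-4-yn-1-yl]oxy}dimethylsilane | C[C@@](CCO[Si](C)(C)C(C)(C)C)(C=C)C#CCOCOC | intermediate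
6 | (2S)-2-{2-[(tert-butyldimethylsilyl)oxy]ethyl}-5-(methoxymethoxy)-2-methylpent-3-ynal | C[C@@](CCO[Si](C)(C)C(C)(C)C)(C=O)C#CCOCOC | intermediate
7 | tert-butyl{[(3R)-3-[(E)-2-chloroethenyl]-6-(methoxymethoxy)-3-methylhex-4-yn-1-yl]oxy}dimethylsilane | C[C@@](CCO[Si](C)(C)C(C)(C)C)(/C=C/Cl)C#CCOCOC | intermediate
8 | (3R)-3-[(E)-2-chloroethenyl]-6-(methoxymethoxy)-3-methylhex-4-yn-1-ol | C[C@@](CCO)(/C=C/Cl)C#CCOCOC | intermediate
9 | (3R)-3-[(E)-2-chloroethenyl]-6-(methoxymethoxy)-3-methylhex-4-ynal | C[C@@](CC=O)(/C=C/Cl)C#CCOCOC | intermediate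
10 | (methoxymethyl)triphenylphosphonium chloride | COC[P+](c1ccccc1)(c1ccccc1)c1ccccc1.[Cl-] | starting material
11 | (2R,3R)-2-chloro-3-[(E)-2-chloroethenyl]-6-(methoxymethoxy)-3-methylhex-4-ynal | C[C@@]([C@@H](Cl)C=O)(/C=C/Cl)C#CCOCOC | intermediate (not isolated)
12 | (3S,4R)-3-chloro-4-[(E)-2-chloroethenyl]-1-methoxy-7-(methoxymethoxy)-4-methylhept-1-en-5-yne, E/Z mixture at the enol ether | C[C@@]([C@@H](Cl)C=COC)(/C=C/Cl)C#CCOCOC | intermediate
13 | (4R,5S)-5-chloro-4-[(E)-2-chloroethenyl]-7,7-dimethoxy-4-methylhept-2-yn-1-ol | C[C@@]([C@@H](Cl)CC(OC)OC)(/C=C/Cl)C#CCO | intermediate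
14 | (2Z,4R,5S)-5-chloro-4-[(E)-2-chloroethenyl]-7,7-dimethoxy-4-methyl-2-(tributylstannyl)hept-2-en-1-ol | C[C@@]([C@@H](Cl)CC(OC)OC)(/C=C/Cl)/C=C(\[Sn](CCCC)(CCCC)CCCC)CO | intermediate (not isolated)
15 | (2Z,4R,5S)-5-chloro-4-[(E)-2-chloroethenyl]-2-iodo-7,7-dimethoxy-4-methylhept-2-en-1-ol | C[C@@]([C@@H](Cl)CC(OC)OC)(/C=C/Cl)/C=C(\I)CO | intermediate
16 | (3S,4R,5Z)-3-chloro-4-[(E)-2-chloroethenyl]-7-hydroxy-6-iodo-4-methylhept-5-enal | C[C@@]([C@@H](Cl)CC=O)(/C=C/Cl)/C=C(\I)CO | intermediate
17 | (1S,4S,5S)-5-chloro-4-[(E)-2-chloroethenyl]-2-(hydroxymethyl)-4-methylcyclohex-2-en-1-ol | C[C@@]1(/C=C/Cl)C=C(CO)[C@@H](O)C[C@@H]1Cl | intermediate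
18 | (3S,4S,6R)-4,6-dichloro-1-(chloromethyl)-3-[(E)-2-chloroethenyl]-3-methylcyclohex-1-ene | C[C@@]1(/C=C/Cl)C=C(CCl)[C@H](Cl)C[C@@H]1Cl | intermediate
19 | (1R,2R,4S,5S)-1-bromo-2,4-dichloro-5-[(E)-2-chloroethenyl]-1-(chloromethyl)-5-methylcyclohexane | C[C@@]1(/C=C/Cl)C[C@@](Br)(CCl)[C@H](Cl)C[C@@H]1Cl | target

Total steps: 14. Longest linear sequence: 14.

**Steps most likely to fail**

Step 14. Protonation of the alkene, which is deactivated by two allylic chlorides, may be slower than ionisation or SN2′ exchange of those chlorides, so halide scrambling can occur, and bromide may enter from the wrong face. The fallback sets out from 18 and replaces the ionic addition by a radical Markovnikov hydrobromination through hydrogen-atom transfer (Co(acac)2 cat., t-BuOOH, Et3SiH, TsBr, n-PrOH, rt). The tertiary C1 radical is not destabilised by the β-chlorines and takes bromine from the sulfonyl bromide. It returns directly at 19 and makes no new compound, F0.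

Step 12. Facial selectivity in the addition to the aldehyde may be poor, giving the carbinol epimer. The fallback sets out from 16 and takes whatever diol mixture the ring closure gives, including the epimer (1R,4S,5S)-5-chloro-4-[(E)-2-chloroethenyl]-2-(hydroxymethyl)-4-methylcyclohex-2-en-1-ol F1. The primary hydroxyl is silylated (TBSCl, imidazole) to give the silyl ether (1R,4S,5S)-2-{[(tert-butyldimethylsilyl)oxy]methyl}-5-chloro-4-[(E)-2-chloroethenyl]-4-methylcyclohex-2-en-1-ol F2. Dess–Martin oxidation converges both epimers on the enone (4S,5S)-2-{[(tert-butyldimethylsilyl)oxy]methyl}-5-chloro-4-[(E)-2-chloroethenyl]-4-methylcyclohex-2-en-1-one F3. A Corey–Bakshi–Shibata reduction, with the oxazaborolidine enantiomer that delivers hydride to the required face and BH3·SMe2, then sets the carbinol by reagent control, giving (1S,4S,5S)-2-{[(tert-butyldimethylsilyl)oxy]methyl}-5-chloro-4-[(E)-2-chloroethenyl]-4-methylcyclohex-2-en-1-ol F4. TBAF returns to the route at 17.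

Step 13. Allylic transposition or ion-pair return (retention) at the ring carbinol may erode regio- and stereochemistry when both hydroxyls are activated together. The fallback sets out from 17 and works stepwise. Corey–Kim chlorination (NCS, Me2S, CH2Cl2, −20 °C) should convert only the primary allylic alcohol, giving (1S,4S,5S)-5-chloro-2-(chloromethyl)-4-[(E)-2-chloroethenyl]-4-methylcyclohex-2-en-1-ol F5. The remaining secondary alcohol is then chlorinated with inversion under neutral conditions by the α-chloroenamine reagent 1-chloro-N,N,2-trimethylprop-1-en-1-amine (CH2Cl2, 0 °C), which returns to the route at 18.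

**Further compounds**
F1 | step 12 | (1R,4S,5S)-5-chloro-4-[(E)-2-chloroethenyl]-2-(hydroxymethyl)-4-methylcyclohex-2-en-1-ol | C[C@@]1(/C=C/Cl)C=C(CO)[C@H](O)C[C@@H]1Cl
F2 | step 12 | (1R,4S,5S)-2-{[(tert-butyldimethylsilyl)oxy]methyl}-5-chloro-4-[(E)-2-chloroethenyl]-4-methylcyclohex-2-en-1-ol | C[C@@]1(/C=C/Cl)C=C(CO[Si](C)(C)C(C)(C)C)[C@H](O)C[C@@H]1Cl
F3 | step 12 | (4S,5S)-2-{[(tert-butyldimethylsilyl)oxy]methyl}-5-chloro-4-[(E)-2-chloroethenyl]-4-methylcyclohex-2-en-1-one | C[C@@]1(/C=C/Cl)C=C(CO[Si](C)(C)C(C)(C)C)C(=O)C[C@@H]1Cl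
F4 | step 12 | (1S,4S,5S)-2-{[(tert-butyldimethylsilyl)oxy]methyl}-5-chloro-4-[(E)-2-chloroethenyl]-4-methylcyclohex-2-en-1-ol | C[C@@]1(/C=C/Cl)C=C(CO[Si](C)(C)C(C)(C)C)[C@@H](O)C[C@@H]1Cl
F5 | step 13 | (1S,4S,5S)-5-chloro-2-(chloromethyl)-4-[(E)-2-chloroethenyl]-4-methylcyclohex-2-en-1-ol | C[C@@]1(/C=C/Cl)C=C(CCl)[C@@H](O)C[C@@H]1Cl
F0 | step 14 | none | none
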